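The synthesis rests on cutting C7–C8 and C9–C10 around a two-carbon vinyl linchpin (C8–C9). The feature exploited is the isolated carbinol C9, flanked by the C8 methylene and the 1,1-disubstituted alkene C10=C10′ and too far from the tetrahydropyran ring (O, C3–C6, C6′) for substrate control. In one operation a nickel-induced 1,2-metallate shift joins three components, forms both bonds and sets C9 as an allylic boronate that oxidises to the alcohol with retention. The precursor is a trans-2,5-disubstituted tetrahydropyran bearing a C7 iodomethyl group and the acrylic acid masked as an allylic silyl ether; it meets vinyllithium and the alkenyl boronate derived from geranylacetone.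

Key step: step 13

Numbering: C1 carboxyl; C2 (methylene C2′); C3 ring OCH; C4, C5 ring CH2; C6 ring CH; C6′ ring OCH2; C7, C8 chain CH2; C9 carbinol; C10 (methylene C10′); C11 onward the tail.

Remark on the chemistry: in a conjunctive coupling boron stays on the vinyl carbon that receives the migrating group. Boron on C9 therefore requires the C10 alkenyl group to migrate from boron and C7 to enter at C8 as the electrophile. The ring fragment is accordingly carried as the C7 iodide (18) and the geranylacetone fragment as its alkenyl boronate (23). Nickel is used because a primary C(sp3) iodide with β-hydrogens is outside the reach of the palladium/bisphosphine system.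

Assumption: vinyllithium 24 is used as a halide-free solution, bought or freshly made from tetravinylstannane and n-BuLi; the ligand antipode for step 13 is fixed by a pilot run.

Step 1
Reactants: 1 hex-5-enoic acid; 2 (4S)-4-benzyl-1,3-oxazolidin-2-one
Product: 4 (4S)-4-benzyl-3-(hex-5-enoyl)-1,3-oxazolidin-2-one, via mixed pivalic anhydride 3 (not isolated)
Conditions: PivCl, Et3N, THF, −20 °C; then LiCl, 2, −20 °C → rt
Reagents that add atoms: none
Why: N-acylation of the oxazolidinone through the mixed anhydride (LiCl/Et3N activation) is the standard entry to this imide class and creates no stereocentre.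

Step 2
Reactants: 4 (4S)-4-benzyl-3-(hex-5-enoyl)-1,3-oxazolidin-2-one
Product: 6 (4S)-4-benzyl-3-[(2R)-2-[(benzyloxy)methyl]hex-5-enoyl]-1,3-oxazolidin-2-one, via chlorotitanium enolate 5 (not isolated)
Conditions: TiCl4, i-Pr2NEt, CH2Cl2, 0 °C; then BnOCH2Cl, 0 °C
Reagents that add atoms: benzyl chloromethyl ether, ClCOCc1ccccc1
Why: Evans alkylation of the chelated (Z)-titanium enolate, in which the chloromethyl ether attacks the face opposite the C4 benzyl group of the auxiliary, sets the future C6 as (R) in the imide.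

Step 3
Reactants: 6 (4S)-4-benzyl-3-[(2R)-2-[(benzyloxy)methyl]hex-5-enoyl]-1,3-oxazolidin-2-one
Product: 7 (2S)-2-[(benzyloxy)methyl]hex-5-en-1-ol
Conditions: LiBH4, MeOH (1 equiv), Et2O, 0 °C
Reagents that add atoms: none
Why: Reductive cleavage of the imide by borohydride reduction of the exocyclic carbonyl should give the primary alcohol (the future C6′–OH) without epimerising C6 and return the auxiliary.

Step 4
Reactants: 7 (2S)-2-[(benzyloxy)methyl]hex-5-en-1-ol; 8 ethyl acrylate
Product: 9 ethyl (2E,6S)-6-[(benzyloxy)methyl]-7-hydroxyhept-2-enoate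
Conditions: second-generation Grubbs catalyst (H2IMes)(PCy3)Cl2Ru=CHPh (3 mol %), CH2Cl2, 40 °C
Reagents that add atoms: none
Why: Olefin cross-metathesis of a terminal alkene with an acrylate is selective for the (E)-configured hetero-product and tolerates the free hydroxyl and the benzyl ether.

Step 5
Reactants: 9 ethyl (2E,6S)-6-[(benzyloxy)methyl]-7-hydroxyhept-2-enoate
Product: 10 ethyl 2-[(2R,5R)-5-[(benzyloxy)methyl]oxan-2-yl]acetate
Conditions: t-BuOK (0.2 equiv), THF, 0 °C → rt (equilibrating)
Reagents that add atoms: none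
Why: Intramolecular oxa-Michael addition (6-exo-trig) under reversible base catalysis closes the tetrahydropyran and sets C3 under thermodynamic control, the diequatorial trans-2,5 isomer being favoured by relay from C6.

Step 6
Reactants: 10 ethyl 2-[(2R,5R)-5-[(benzyloxy)methyl]oxan-2-yl]acetate
Product: 11 ethyl 2-[(2R,5R)-5-(hydroxymethyl)oxan-2-yl]acetate
Conditions: H2 (1 atm), Pd/C, EtOH, rt
Reagents that add atoms: none
Why: Hydrogenolysis of the benzyl ether is clean here because the molecule carries no alkene at this stage.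

Step 7
Reactants: 11 ethyl 2-[(2R,5R)-5-(hydroxymethyl)oxan-2-yl]acetate
Product: 12 ethyl 2-[(2R,5S)-5-(iodomethyl)oxan-2-yl]acetate
Conditions: PPh3, I2, imidazole, CH2Cl2, 0 °C → rt
Reagents that add atoms: iodine, II
Why: Appel-type iodination converts the primary C7 alcohol into the iodide by SN2 displacement of the alkoxyphosphonium ion, leaving both stereocentres untouched.

Step 8
Reactants: 12 ethyl 2-[(2R,5S)-5-(iodomethyl)oxan-2-yl]acetate
Product: 16 ethyl 2-[(2R,5S)-5-(iodomethyl)oxan-2-yl]prop-2-enoate, via lithium enolate 13 (not isolated), via Mannich base 14 (not isolated), via ammonium iodide 15 (not isolated)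
Conditions: LiN(i-Pr)2, THF, −78 °C; CH2=NMe2+ I−, −78 °C → rt; then MeI, MeOH, rt; then aq. NaHCO3, CH2Cl2, rt
Reagents that add atoms: N,N-dimethylmethyleneiminium iodide, C=[N+](C)C.[I-]
Why: Ester-enolate Mannich reaction, N-methylation and E1cB loss of trimethylamine is the standard α-methylenation of an ester, and at −78 °C the iminium ion should trap the enolate far faster than the hindered primary iodide is alkylated, while the trans ring geometry rules out intramolecular alkylation.

Step 9
Reactants: 16 ethyl 2-[(2R,5S)-5-(iodomethyl)oxan-2-yl]prop-2-enoate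
Product: 17 2-[(2R,5S)-5-(iodomethyl)oxan-2-yl]prop-2-en-1-ol
Conditions: i-Bu2AlH (2.5 equiv), CH2Cl2, −78 °C; aq. potassium sodium tartrate
Reagents that add atoms: none
Why: 1,2-Reduction of the α-substituted acrylate by the aluminium hydride at −78 °C gives the allylic alcohol, and a primary alkyl iodide is inert at this temperature.

Step 10
Reactants: 17 2-[(2R,5S)-5-(iodomethyl)oxan-2-yl]prop-2-en-1-ol
Product: 18 tert-butyl({2-[(2R,5S)-5-(iodomethyl)oxan-2-yl]prop-2-en-1-yl}oxy)dimethylsilane
Conditions: TBSCl, imidazole, CH2Cl2, 0 °C → rt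
Reagents that add atoms: tert-butyldimethylsilyl chloride, CC(C)(C)[Si](C)(C)Cl
Why: Silylation masks the allylic alcohol (the latent acrylic acid) as an ether that is inert to the boron ate complex, to nickel and to basic peroxide.

Step 11
Reactants: 19 geranylacetone
Product: 21 (5E)-6,10-dimethylundeca-1,5,9-trien-2-yl trifluoromethanesulfonate, via lithium enolate 20 (not isolated)
Conditions: LiN(i-Pr)2, THF, −78 °C; PhNTf2, −78 → 0 °C
Reagents that add atoms: N-phenylbis(trifluoromethanesulfonimide), O=S(=O)(N(c1ccccc1)S(=O)(=O)C(F)(F)F)C(F)(F)F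
Why: Kinetic deprotonation of the methyl ketone at the methyl group and O-sulfonylation of the terminal enolate gives the 1,1-disubstituted enol triflate that carries C10=C10′, with the isolated trisubstituted alkenes untouched.

Step 12
Reactants: 21 (5E)-6,10-dimethylundeca-1,5,9-trien-2-yl trifluoromethanesulfonate; 22 bis(pinacolato)diboron
Product: 23 2-[(5E)-6,10-dimethylundeca-1,5,9-trien-2-yl]-4,4,5,5-tetramethyl-1,3,2-dioxaborolane
Conditions: PdCl2(PPh3)2 (3 mol %), PPh3 (6 mol %), KOPh, toluene, 50 °C
Reagents that add atoms: none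
Why: Miyaura borylation of the alkenyl triflate (oxidative addition to zerovalent palladium, phenoxide-assisted transmetalation with the diboron, reductive elimination) places boron on C10 without moving the alkene.

Step 13
Reactants: 23 2-[(5E)-6,10-dimethylundeca-1,5,9-trien-2-yl]-4,4,5,5-tetramethyl-1,3,2-dioxaborolane; 24 vinyllithium; 18 tert-butyl({2-[(2R,5S)-5-(iodomethyl)oxan-2-yl]prop-2-en-1-yl}oxy)dimethylsilane
Product: 26 2-[(3R,7E)-1-[(3S,6R)-6-{3-[(tert-butyldimethylsilyl)oxy]prop-1-en-2-yl}oxan-3-yl]-8,12-dimethyl-4-methylidenetrideca-7,11-dien-3-yl]-4,4,5,5-tetramethyl-1,3,2-dioxaborolane, via bis(alkenyl) boron ate complex 25 (not isolated)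
Conditions: 24, THF, 0 °C → rt; then 18 (limiting), NiBr2·glyme (10 mol %), Ph-Pybox (12 mol %, the enantiomer that delivers the (9R)-boronate), THF/DMSO, rt
Reagents that add atoms: none
Why: Proposed new method: vinyllithium adds to boron of 23 to give the tetracoordinate bis(alkenyl) boronate 25; an alkyl–nickel species formed from iodide 18 (halogen abstraction by low-valent nickel and radical recombination) binds the unsubstituted vinyl group of 25 and triggers anti 1,2-migration of the C10 alkenyl group from boron to C9 while C8 bonds to nickel, and C(sp3)–C(sp3) reductive elimination then joins C7 to C8. The closest known reactions are the nickel/Pybox-catalysed enantioselective conjunctive coupling of vinylboron ate complexes with unactivated primary alkyl iodides and the palladium-catalysed conjunctive coupling of bis(alkenyl) borates, in which a substituted alkenyl group migrates to give α-chiral allylic boronates; pairing an alkenyl migrating group with a C(sp3) iodide is the untested element. No ring is closed. C9 is the only new stereocentre and is set by the chiral ligand, which selects the face of the vinyl group presented to nickel, so the outcome is catalyst-controlled and independent of the distant C3 and C6 centres. The step needs nickel to engage the vinyl rather than the 1,1-disubstituted alkenyl group (secured by the steric difference), carbon rather than a pinacol oxygen to migrate (secured by the high migratory aptitude of an sp2 carbon), and the metallate shift to outrun direct alkenyl transfer and β-hydride loss from the C7–nickel species (favoured by the tridentate ligand and the electron-rich ate complex).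

Step 14
Reactants: 26 the C9 pinacol boronate from step 13
Product: 27 (3R,7E)-1-[(3S,6R)-6-{3-[(tert-butyldimethylsilyl)oxy]prop-1-en-2-yl}oxan-3-yl]-8,12-dimethyl-4-methylidenetrideca-7,11-dien-3-ol
Conditions: 30% H2O2, 3 M NaOH, THF, 0 °C → rt
Reagents that add atoms: hydrogen peroxide, OO
Why: Oxidation of the C–B bond by hydroperoxide proceeds by 1,2-shift of carbon from boron to oxygen with retention, so the (9R)-allylic alcohol should form without allylic transposition.

Step 15
Reactants: 27 the C9 alcohol with C1 silyl ether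
Product: 28 (3R,7E)-1-[(3S,6R)-6-(3-hydroxyprop-1-en-2-yl)oxan-3-yl]-8,12-dimethyl-4-methylidenetrideca-7,11-dien-3-ol
Conditions: Bu4NF, THF, 0 °C → rt
Reagents that add atoms: none
Why: Fluoride-induced desilylation, driven by the Si–F bond, frees the primary allylic alcohol and touches nothing else.

Step 16
Reactants: 28 the C1,C9 diol
Product: 29 2-[(2R,5S)-5-[(3R,7E)-3-hydroxy-8,12-dimethyl-4-methylidenetrideca-7,11-dien-1-yl]oxan-2-yl]prop-2-enal
Conditions: TEMPO (10 mol %), PhI(OAc)2, CH2Cl2, rt
Reagents that add atoms: none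
Why: Oxoammonium oxidation is strongly selective for the unhindered primary allylic alcohol over the secondary C9 alcohol and stops at the enal under anhydrous conditions.

Step 17
Reactants: 29 the hydroxy enal
Product: 30 2-[(2R,5S)-5-[(3R,7E)-3-hydroxy-8,12-dimethyl-4-methylidenetrideca-7,11-dien-1-yl]oxan-2-yl]prop-2-enoic acid (CNP0197923.2)
Conditions: NaClO2, NaH2PO4, 2-methylbut-2-ene, t-BuOH/H2O, rt
Reagents that add atoms: sodium chlorite, [Na+].[O-]Cl=O
Why: Pinnick oxidation converts the enal into the acid under buffered conditions, with 2-methylbut-2-ene scavenging HOCl so that the trisubstituted alkenes and the allylic alcohol should survive.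

Compound list
1 | hex-5-enoic acid | C=CCCCC(=O)O | starting material
2 | (4S)-4-benzyl-1,3-oxazolidin-2-one | O=C1N[C@@H](Cc2ccccc2)CO1 | starting material
3 | hex-5-enoic pivalic anhydride (formed in the flask) | C=CCCCC(=O)OC(=O)C(C)(C)C | intermediate
4 | (4S)-4-benzyl-3-(hex-5-enoyl)-1,3-oxazolidin-2-one | C=CCCCC(=O)N1[C@@H](Cc2ccccc2)COC1=O | intermediate
5 | trichlorotitanium (Z)-enolate of 4 (formed in the flask) | C=CCC/C=C(\O[Ti](Cl)(Cl)Cl)N1[C@@H](Cc2ccccc2)COC1=O | intermediate
6 | (4S)-4-benzyl-3-[(2R)-2-[(benzyloxy)methyl]hex-5-enoyl]-1,3-oxazolidin-2-one | C=CCC[C@H](COCc1ccccc1)C(=O)N1[C@@H](Cc2ccccc2)COC1=O | intermediate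
7 | (2S)-2-[(benzyloxy)methyl]hex-5-en-1-ol | C=CCC[C@@H](CO)COCc1ccccc1 | intermediate
8 | ethyl acrylate | C=CC(=O)OCC | starting material
9 | ethyl (2E,6S)-6-[(benzyloxy)methyl]-7-hydroxyhept-2-enoate | CCOC(=O)/C=C/CC[C@@H](CO)COCc1ccccc1 | intermediate
10 | ethyl 2-[(2R,5R)-5-[(benzyloxy)methyl]oxan-2-yl]acetate (trans ring) | c1ccccc1COC[C@H]1CC[C@H](CC(=O)OCC)OC1 | intermediate
11 | ethyl 2-[(2R,5R)-5-(hydroxymethyl)oxan-2-yl]acetate | OC[C@H]1CC[C@H](CC(=O)OCC)OC1 | intermediate
12 | ethyl 2-[(2R,5S)-5-(iodomethyl)oxan-2-yl]acetate | IC[C@H]1CC[C@H](CC(=O)OCC)OC1 | intermediate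
13 | lithium enolate of 12 (formed in the flask) | IC[C@H]1CC[C@H](C=C([O-])OCC)OC1.[Li+] | intermediate
14 | ethyl 3-(dimethylamino)-2-[(2R,5S)-5-(iodomethyl)oxan-2-yl]propanoate, both α-epimers (formed in the flask) | IC[C@H]1CC[C@H](C(CN(C)C)C(=O)OCC)OC1 | intermediate
15 | 3-ethoxy-2-[(2R,5S)-5-(iodomethyl)oxan-2-yl]-N,N,N-trimethyl-3-oxopropan-1-aminium iodide (formed in the flask) | IC[C@H]1CC[C@H](C(C[N+](C)(C)C)C(=O)OCC)OC1.[I-] | intermediate
16 | ethyl 2-[(2R,5S)-5-(iodomethyl)oxan-2-yl]prop-2-enoate | IC[C@H]1CC[C@H](C(=C)C(=O)OCC)OC1 | intermediate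
17 | 2-[(2R,5S)-5-(iodomethyl)oxan-2-yl]prop-2-en-1-ol | IC[C@H]1CC[C@H](C(=C)CO)OC1 | intermediate
18 | tert-butyl({2-[(2R,5S)-5-(iodomethyl)oxan-2-yl]prop-2-en-1-yl}oxy)dimethylsilane (key-step precursor) | IC[C@H]1CC[C@H](C(=C)CO[Si](C)(C)C(C)(C)C)OC1 | intermediate
19 | geranylacetone, (5E)-6,10-dimethylundeca-5,9-dien-2-one | CC(=O)CC/C=C(\C)CCC=C(C)C | starting material
20 | terminal lithium enolate of 19 (formed in the flask) | [Li+].[O-]C(=C)CC/C=C(\C)CCC=C(C)C | intermediate
21 | (5E)-6,10-dimethylundeca-1,5,9-trien-2-yl trifluoromethanesulfonate | C=C(OS(=O)(=O)C(F)(F)F)CC/C=C(\C)CCC=C(C)C | intermediate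
22 | bis(pinacolato)diboron | CC1(C)OB(OC1(C)C)B1OC(C)(C)C(C)(C)O1 | starting material
23 | 2-[(5E)-6,10-dimethylundeca-1,5,9-trien-2-yl]-4,4,5,5-tetramethyl-1,3,2-dioxaborolane | C=C(B1OC(C)(C)C(C)(C)O1)CC/C=C(\C)CCC=C(C)C | intermediate
24 | vinyllithium | [Li]C=C | starting material
25 | lithium [(5E)-6,10-dimethylundeca-1,5,9-trien-2-yl](ethenyl)(pinacolato)borate (formed in the flask) | [Li+].C=C[B-]1(C(=C)CC/C=C(\C)CCC=C(C)C)OC(C)(C)C(C)(C)O1 | intermediate
26 | 2-[(3R,7E)-1-[(3S,6R)-6-{3-[(tert-butyldimethylsilyl)oxy]prop-1-en-2-yl}oxan-3-yl]-8,12-dimethyl-4-methylidenetrideca-7,11-dien-3-yl]-4,4,5,5-tetramethyl-1,3,2-dioxaborolane (key-step product) | C=C(CC/C=C(\C)CCC=C(C)C)[C@H](B1OC(C)(C)C(C)(C)O1)CC[C@H]2CC[C@H](C(=C)CO[Si](C)(C)C(C)(C)C)OC2 | intermediate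
27 | (3R,7E)-1-[(3S,6R)-6-{3-[(tert-butyldimethylsilyl)oxy]prop-1-en-2-yl}oxan-3-yl]-8,12-dimethyl-4-methylidenetrideca-7,11-dien-3-ol | C=C(CC/C=C(\C)CCC=C(C)C)[C@H](O)CC[C@H]1CC[C@H](C(=C)CO[Si](C)(C)C(C)(C)C)OC1 | intermediate
28 | (3R,7E)-1-[(3S,6R)-6-(3-hydroxyprop-1-en-2-yl)oxan-3-yl]-8,12-dimethyl-4-methylidenetrideca-7,11-dien-3-ol | C=C(CC/C=C(\C)CCC=C(C)C)[C@H](O)CC[C@H]1CC[C@H](C(=C)CO)OC1 | intermediate
29 | 2-[(2R,5S)-5-[(3R,7E)-3-hydroxy-8,12-dimethyl-4-methylidenetrideca-7,11-dien-1-yl]oxan-2-yl]prop-2-enal | C=C(CC/C=C(\C)CCC=C(C)C)[C@H](O)CC[C@H]1CC[C@H](C(=C)C=O)OC1 | intermediate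
30 | 2-[(2R,5S)-5-[(3R,7E)-3-hydroxy-8,12-dimethyl-4-methylidenetrideca-7,11-dien-1-yl]oxan-2-yl]prop-2-enoic acid | C=C(CC/C=C(\C)CCC=C(C)C)[C@H](O)CC[C@H]1CC[C@H](C(=C)C(=O)O)OC1 | target

Total steps: 17. Longest linear sequence: 15 steps (steps 1–10, then 13–17); steps 11–12 form the two-step branch to boronate 23.

Steps most likely to fail

1. Step 13 (labelled). The alkyl–nickel species may take an alkenyl or vinyl group by direct transmetalation instead of inducing the 1,2-shift, may lose a β-hydride, or the ligand may give poor facial selectivity at C9. The fallback uses known chemistry and sets out from iodide 18. Displacement with LiCH2CN (THF, −78 °C → rt) should give 3-[(3S,6R)-6-{3-[(tert-butyldimethylsilyl)oxy]prop-1-en-2-yl}oxan-3-yl]propanenitrile F1. Reduction with i-Bu2AlH (CH2Cl2, −78 °C, then aqueous acid) should give 3-[(3R,6R)-6-{3-[(tert-butyldimethylsilyl)oxy]prop-1-en-2-yl}oxan-3-yl]propanal F2. Nozaki–Hiyama–Kishi coupling of F2 with enol triflate 21 (CrCl2, NiCl2 cat., DMF) should give the C9-epimeric allylic alcohol (3RS,7E)-1-[(3S,6R)-6-{3-[(tert-butyldimethylsilyl)oxy]prop-1-en-2-yl}oxan-3-yl]-8,12-dimethyl-4-methylidenetrideca-7,11-dien-3-ol F3. Dess–Martin periodinane should give the enone (7E)-1-[(3R,6R)-6-{3-[(tert-butyldimethylsilyl)oxy]prop-1-en-2-yl}oxan-3-yl]-8,12-dimethyl-4-methylidenetrideca-7,11-dien-3-one F4. Corey–Bakshi–Shibata reduction ((S)-2-methyl-CBS-oxazaborolidine, catecholborane, toluene, −78 °C; the alkenyl group acts as the large substituent) should give the (9R)-alcohol 27, where the route is rejoined.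

2. Step 5. Incomplete equilibration, or a weak kinetic preference, may leave a substantial share of the cis ring isomer, and ester exchange with the alkoxide may complicate the mixture. The fallback replaces thermodynamic by kinetic stereocontrol and sets out from alcohol 7. Ozonolysis (O3, CH2Cl2, −78 °C; PPh3) should give the lactol (5R)-5-[(benzyloxy)methyl]oxan-2-ol F5. Oxidation (TEMPO, PhI(OAc)2, CH2Cl2) should give the lactone (5R)-5-[(benzyloxy)methyl]oxan-2-one F6. Addition of the lithium enolate of ethyl acetate (LiN(i-Pr)2, EtOAc, THF, −78 °C) should give the hemiketal ethyl 2-[(5R)-5-[(benzyloxy)methyl]-2-hydroxyoxan-2-yl]acetate F7. Reduction with Et3SiH/BF3·OEt2 (CH2Cl2, −78 °C) proceeds by axial hydride delivery to the oxocarbenium ion whose C6 substituent is pseudo-equatorial and should give trans ester 10, where the route is rejoined.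

3. Step 8. Alkylation or elimination at the primary iodide by the enolate, the Mannich amine or the base may compete with the methylenation. The fallback installs the methylene before the iodine and sets out from hydroxy ester 11. α-Methylenation of its alkoxide–enolate dianion (2.2 equiv LiN(i-Pr)2, THF, −78 °C; CH2=NMe2+ I−; then MeI; then aq. NaHCO3) should give ethyl 2-[(2R,5R)-5-(hydroxymethyl)oxan-2-yl]prop-2-enoate F8. Iodination (PPh3, I2, imidazole, CH2Cl2) then gives acrylate 16, where the route is rejoined.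

Further compounds
F1 | step 13 | 3-[(3S,6R)-6-{3-[(tert-butyldimethylsilyl)oxy]prop-1-en-2-yl}oxan-3-yl]propanenitrile | N#CCC[C@H]1CC[C@H](C(=C)CO[Si](C)(C)C(C)(C)C)OC1
F2 | step 13 | 3-[(3R,6R)-6-{3-[(tert-butyldimethylsilyl)oxy]prop-1-en-2-yl}oxan-3-yl]propanal | O=CCC[C@H]1CC[C@H](C(=C)CO[Si](C)(C)C(C)(C)C)OC1
F3 | step 13 | (3RS,7E)-1-[(3S,6R)-6-{3-[(tert-butyldimethylsilyl)oxy]prop-1-en-2-yl}oxan-3-yl]-8,12-dimethyl-4-methylidenetrideca-7,11-dien-3-ol | C=C(CC/C=C(\C)CCC=C(C)C)C(O)CC[C@H]1CC[C@H](C(=C)CO[Si](C)(C)C(C)(C)C)OC1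
F4 | step 13 | (7E)-1-[(3R,6R)-6-{3-[(tert-butyldimethylsilyl)oxy]prop-1-en-2-yl}oxan-3-yl]-8,12-dimethyl-4-methylidenetrideca-7,11-dien-3-one | C=C(CC/C=C(\C)CCC=C(C)C)C(=O)CC[C@H]1CC[C@H](C(=C)CO[Si](C)(C)C(C)(C)C)OC1
F5 | step 5 | (5R)-5-[(benzyloxy)methyl]oxan-2-ol | OC1CC[C@H](COCc2ccccc2)CO1
F6 | step 5 | (5R)-5-[(benzyloxy)methyl]oxan-2-one | O=C1CC[C@H](COCc2ccccc2)CO1
F7 | step 5 | ethyl 2-[(5R)-5-[(benzyloxy)methyl]-2-hydroxyoxan-2-yl]acetate | CCOC(=O)CC1(O)CC[C@H](COCc2ccccc2)CO1
F8 | step 8 | ethyl 2-[(2R,5R)-5-(hydroxymethyl)oxan-2-yl]prop-2-enoate | OC[C@H]1CC[C@H](C(=C)C(=O)OCC)OC1
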